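## Structural features

Ring positions are written Cn(ring), for example C4(D). Compound 25 is a linear chain of six benzene rings, A to F, joined by five diaryl ether oxygens and carrying sixteen free phenolic hydroxyls. Ring A is a 2,4,6-trihydroxyphenyl cap, rings B and D are para-linked 3,5-dihydroxy-1,4-phenylene units, rings C and E are ortho-linked 3,4,5-trihydroxy-1,2-phenylene units, and ring F is a 3,4,5-trihydroxyphenyl cap; the links are C1(A)–O–C1(B), C4(B)–O–C1(C), C6(C)–O–C1(D), C4(D)–O–C1(E) and C6(E)–O–C1(F). There is no stereocentre, so no stereocentres adjoin and no configuration has to be set. The fragile part is the free polyphenol: the vicinal triols of rings C, E and F and the phloroglucinol ring A are oxidised by air, fastest in base, so all sixteen hydroxyls should be unmasked in the last step. The real difficulty is five aryl C–O bonds on very electron-rich rings, each with one terminus flanked by two oxygen substituents: C1(A), C4(B), C6(C), C4(D) and C6(E). Three of these, C4(B), C6(C) and C6(E), can be handled by letting the hindered carbon carry the phenol oxygen or sit next to an activating formyl group. The key step exploits the other two: C1(A), between the oxygens on C2(A) and C6(A), and C4(D), between those on C3(D) and C5(D), are each the ipso carbon of a 2,6-dimethoxybenzoic acid, which can be esterified with the phenols on C1(B) and C1(E) and then freed of CO.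

## Logic of the disconnections

25 to 24: the sixteen O–CH3 bonds are added in the retrosynthetic sense. Methyl is the one ether that survives zerovalent nickel at 150 °C, and every ring building block is sold methylated. The gain is a neutral, chromatographable penultimate compound; the demand is one exhaustive demethylation that leaves the five diaryl ether bonds alone.

24 to 23: the C1(A)–O and C4(D)–O ether bonds are cut and a carbonyl is inserted into each, giving a bis-ester. These are the two ether carbons that cannot be reached as electrophiles, whereas the corresponding esters form by simple acylation. The gain is a three-piece assembly (ring A, a BCD unit, an EF unit). The demand is a double CO extrusion that attacks only the two acyl C–O bonds. A ring-by-ring count (sixteen oxygen substituents, five links, acyl carbons on C1(A) and C4(D)) shows 23, 24 and 25 to be mutually consistent, so no structure needs correcting.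

23 to 20 and 21: the ester C(acyl)–O bond at C1(B) is cut. Ring A then enters last as a purchasable acid. The demand is acylation of an unhindered phenol by a hindered acid chloride (22) without transesterifying the D–E ester already present.

20 to 19: a benzyl group is placed on the C1(B) oxygen. A BCD acid with a free C1(B) hydroxyl would, once activated, acylate its own kind and oligomerise, so this oxygen stays masked until the D–E ester exists. Benzyl survives copper coupling, peracid, chlorite and acid chloride formation and is removed by neutral hydrogenolysis, which aryl esters tolerate. The cost is one protection and one deprotection step.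

19 to 12 and 17: the ester C(acyl)–O bond at C1(E) is cut, dividing the molecule into two fragments of similar size. The demand is acylation of an ortho-aryloxy phenol by a 2,6-dimethoxybenzoyl chloride (18).

12 to 11 to 9 and 10: the acid is traced to the aldehyde, then the O–C1(D) bond is cut. C1(D) has two hydrogen neighbours and a para formyl group, so it is the natural electrophile, and the hindered C6(C) carries the oxygen. The demand is copper coupling of a doubly ortho-substituted phenol, then an aldehyde oxidation that does not chlorinate the rings.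

9 to 7 (through 8) to 4 and 6: the C6(C) hydroxyl is traced to a formyl group, then the O–C1(C) bond is cut. The formyl group of 6 works twice: it activates the neighbouring bromide for coupling and then becomes the C6(C) oxygen. The hindered C4(B) enters as the phenol 4. The demand is a hindered Ullmann coupling and a peracid oxidation in which aryl migration beats hydride migration.

6 to 5, and 4 to 2 (through 3) to 1: the formyl C–C bond of 6 is cut; the two free positions of 5 are equivalent, so one aldehyde is expected. The phenol oxygen of 4 is traced to a formyl group and the benzyl O–C bond is cut, giving 1.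

17 to 15 (through 16) to 13 and 14: the C1(E) hydroxyl is traced to a formyl group and the O–C6(E) bond is cut. Here the hindered C6(E) is the electrophile, but it is activated by the ortho formyl group and the nucleophile 13 is unhindered.

## Other disconnections considered

Alternative 1: The cut goes through ring A: the C4(A)–C5(A) ring bond is broken and the ring unfolds into the triketide ester A1, methyl 4-[4-(benzyloxy)-3,5-dimethoxyphenoxy]-3,5-dioxohexanoate. The future C1(A)–O bond is then an sp3 C–O bond, made by alkylating the ring B phenoxide. In the forward step excess strong amide base would form the polyanion of A1; its terminal methyl carbanion would add to the ester carbonyl (intramolecular Claisen condensation), and loss of methoxide and enolisation would give the phloroglucinol A2.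
- In its favour: the hindered C1(A)–O bond is never made on an arene, and no transition metal or high temperature is needed. The reaction type is classical carbonyl chemistry, so on mechanistic precedent this alternative is the better of the two.
- Against it here: attack of the C5 enolate oxygen on the ester would give the pyranone A3, the usual fate of 3,5-dioxohexanoates. An α-aryloxy ketone polyanion may also expel aryloxide. Ring A emerges as a free triol that must be methylated before any copper step, and C4(D) is left unsolved.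
- Comparison: on the B–C coupling the two plans are equal, since both need a hindered phenol at C4(B). On step economy the chosen plan is better: ring A is bought as 21 and attached in one acylation, whereas A1 needs about three steps before the cyclisation and a methylation after it.

Alternative 2: Ring C is taken apart into a four-carbon squarate unit (C3(C) to C6(C)) and a two-carbon aryloxyvinyl unit (C1(C), C2(C)). The precursor is the cyclobutenone A4, 4-[(Z)-2-{2,6-dimethoxy-4-(2,4,6-trimethoxyphenoxy)phenoxy}ethenyl]-2,3,4-trimethoxycyclobut-2-en-1-one. Heating would open the four-membered ring to the dienylketene A5, with the 4-methoxy group expected to rotate outward. A 6π electrocyclisation would then join the ketene carbon to the aryloxy-bearing vinyl carbon (the C6(C)–C1(C) bond), and tautomerisation would give the phenol A6, the ABC analogue of 9 and the same compound as F7 below.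
- In its favour: all five oxygens of ring C are placed by construction, the C6(C) hydroxyl emerges free, and the B–C ether oxygen is attached at the vinyl stage, so no aryl coupling at C1(C) is needed; on that bond it is better than step 4. The thermal ring expansion of 4-alkenylcyclobutenones to phenols is an established reaction class, so on precedent it is also better than step 13.
- Against it here: the AB phenol it starts from already contains the C1(A)–O ether, which must still be made the hard way, and C4(D) is untouched. The 2-aryloxyvinyl organometallic needed to make A4 is prone to β-elimination of aryloxide. A ring that can be bought fully oxygenated is built from scratch.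
- Comparison: the two plans are equal in what they deliver for ring C, a free C6(C) phenol ready for coupling with 10. On step economy the chosen plan is better: about five steps would be needed for what steps 3 to 5 do in three.

Alternative 3: The cut removes two adjacent bonds of ring E, C1(E)–O and C6(E)–I. Fluoride would release 3,4,5-trimethoxybenzyne A8 from the silyl triflate A7. The phenoxide of 4-chloro-2,6-dimethoxyphenol A9 would add at C1(E), the aryne carbon remote from the methoxy group, and the C6(E) aryl anion would take iodine from a perfluoroalkyl iodide to give A10, 1-(4-chloro-2,6-dimethoxyphenoxy)-2-iodo-3,4,5-trimethoxybenzene.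
- In its favour: the C4(D)–O–C1(E) ether is formed directly at the doubly flanked ring D oxygen under mild, metal-free conditions, and aryne additions care little about hindrance in the nucleophile. For this one bond it is the better of the two plans, since it is known chemistry and needs no CO extrusion. The regiochemistry follows from the polarisation of the aryne by the neighbouring methoxy group, which is about as dependable as the chemoselectivity the nickel step relies on (equal).
- Against it here: A7 takes about four steps to make. The C6(E) iodide of A10 is flanked by two oxygens on an electron-rich ring, the worst kind of electrophile for the coupling with 13. The ring D chloride is an unactivated handle for the C–D ether. The aryl anion may be protonated instead of iodinated. C1(A) is left unsolved.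
- Comparison: on step economy the chosen plan is better: the EF phenol 17 takes two steps and the D–E bond shares one operation with the A–B bond.

Key step: step 13

Assumption: compounds 1, 5, 10, 13, 14 and 21 are taken as purchasable; no compound of the route has a stereocentre, so its SMILES strings carry no stereodescriptors.

## Route

Step 1
Reactants: 1 4-hydroxy-2,6-dimethoxybenzaldehyde
Product: 2 4-(benzyloxy)-2,6-dimethoxybenzaldehyde
Conditions: BnBr, K2CO3, DMF, 60 °C
Reagents that add atoms: benzyl bromide, BrCc1ccccc1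
Why: Williamson ether synthesis; the phenoxide of 1 is the only nucleophilic site and is alkylated at oxygen by the benzylic bromide.

Step 2
Reactants: 2 4-(benzyloxy)-2,6-dimethoxybenzaldehyde
Product: 4 4-(benzyloxy)-2,6-dimethoxyphenol, via aryl formate 3 (not isolated)
Conditions: mCPBA, CH2Cl2, 0 °C to rt; aqueous Na2S2O3/NaHCO3 wash; then K2CO3 (cat.), MeOH, rt
Reagents that add atoms: mCPBA, OOC(=O)c1cccc(Cl)c1
Why: Baeyer–Villiger oxidation (Dakin-type); the aryl group, made electron-rich by two ortho methoxy groups and a para benzyloxy group, migrates in preference to hydride, and the formate 3 is methanolysed only after the peracid has been washed out, so the oxidisable phenol never meets the oxidant.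

Step 3
Reactants: 5 5-bromo-1,2,3-trimethoxybenzene
Product: 6 6-bromo-2,3,4-trimethoxybenzaldehyde
Conditions: Cl2CHOMe, TiCl4, CH2Cl2, −10 °C to 0 °C; then H2O
Reagents that add atoms: dichloromethyl methyl ether, COC(Cl)Cl; water, O
Why: Rieche formylation (electrophilic aromatic substitution); the two free positions of 5 are equivalent by symmetry and each is ortho and para to a methoxy group, so a single aldehyde should form after hydrolysis.

Step 4
Reactants: 4 4-(benzyloxy)-2,6-dimethoxyphenol; 6 6-bromo-2,3,4-trimethoxybenzaldehyde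
Product: 7 6-[4-(benzyloxy)-2,6-dimethoxyphenoxy]-2,3,4-trimethoxybenzaldehyde
Conditions: CuI (10 mol%), picolinic acid (20 mol%), K3PO4, DMSO, 90 °C, Ar
Reagents that add atoms: none
Why: Ullmann-type C–O coupling catalysed by monovalent copper; the picolinate ligand system is the one established for 2,6-disubstituted phenols, the ortho formyl group of 6 activates the C–Br bond, and the hindered carbon C4(B) enters as the phenol and not as the halide.

Step 5
Reactants: 7 6-[4-(benzyloxy)-2,6-dimethoxyphenoxy]-2,3,4-trimethoxybenzaldehyde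
Product: 9 6-[4-(benzyloxy)-2,6-dimethoxyphenoxy]-2,3,4-trimethoxyphenol, via aryl formate 8 (not isolated)
Conditions: mCPBA, CH2Cl2, 0 °C to rt; aqueous Na2S2O3/NaHCO3 wash; then K2CO3 (cat.), MeOH, rt
Reagents that add atoms: mCPBA, OOC(=O)c1cccc(Cl)c1
Why: Baeyer–Villiger oxidation as in step 2; the formyl-bearing carbon has aryloxy and methoxy groups ortho and a methoxy group para, which favours aryl migration, and the benzyl and diaryl ethers are inert to the peracid at this temperature.

Step 6
Reactants: 9 6-[4-(benzyloxy)-2,6-dimethoxyphenoxy]-2,3,4-trimethoxyphenol; 10 4-bromo-2,6-dimethoxybenzaldehyde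
Product: 11 4-{6-[4-(benzyloxy)-2,6-dimethoxyphenoxy]-2,3,4-trimethoxyphenoxy}-2,6-dimethoxybenzaldehyde
Conditions: CuI (10 mol%), picolinic acid (20 mol%), K3PO4, DMSO, 100 °C, Ar
Reagents that add atoms: none
Why: Ullmann-type C–O coupling; the bromide of 10 has two hydrogen neighbours and a para formyl group, the most favourable electrophile of the route, which offsets the doubly ortho-substituted phenoxide of 9.

Step 7
Reactants: 11 4-{6-[4-(benzyloxy)-2,6-dimethoxyphenoxy]-2,3,4-trimethoxyphenoxy}-2,6-dimethoxybenzaldehyde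
Product: 12 4-{6-[4-(benzyloxy)-2,6-dimethoxyphenoxy]-2,3,4-trimethoxyphenoxy}-2,6-dimethoxybenzoic acid
Conditions: NaClO2, NaH2PO4, 2-methyl-2-butene, t-BuOH/THF/H2O, rt
Reagents that add atoms: sodium chlorite, [Na+].[O-]Cl=O
Why: Pinnick oxidation of a non-enolisable aryl aldehyde; excess 2-methyl-2-butene traps HOCl before it can chlorinate the electron-rich rings, and the benzyl ether is untouched.

Step 8
Reactants: 13 3,4,5-trimethoxyphenol; 14 2-bromo-3,4,5-trimethoxybenzaldehyde
Product: 15 3,4,5-trimethoxy-2-(3,4,5-trimethoxyphenoxy)benzaldehyde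
Conditions: CuI (10 mol%), picolinic acid (20 mol%), K3PO4, DMSO, 90 °C, Ar
Reagents that add atoms: none
Why: Ullmann-type C–O coupling; the nucleophile 13 is an unhindered, electron-rich phenol, and the C–Br bond of 14, although next to a methoxy group, is activated by the ortho formyl group.

Step 9
Reactants: 15 3,4,5-trimethoxy-2-(3,4,5-trimethoxyphenoxy)benzaldehyde
Product: 17 3,4,5-trimethoxy-2-(3,4,5-trimethoxyphenoxy)phenol, via aryl formate 16 (not isolated)
Conditions: mCPBA, CH2Cl2, 0 °C to rt; aqueous Na2S2O3/NaHCO3 wash; then K2CO3 (cat.), MeOH, rt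
Reagents that add atoms: mCPBA, OOC(=O)c1cccc(Cl)c1
Why: Baeyer–Villiger oxidation as in steps 2 and 5; the ortho aryloxy and para methoxy groups direct aryl migration, and mild methanolysis of 16 releases the C1(E) phenol.

Step 10
Reactants: 12 4-{6-[4-(benzyloxy)-2,6-dimethoxyphenoxy]-2,3,4-trimethoxyphenoxy}-2,6-dimethoxybenzoic acid; 17 3,4,5-trimethoxy-2-(3,4,5-trimethoxyphenoxy)phenol
Product: 19 3,4,5-trimethoxy-2-(3,4,5-trimethoxyphenoxy)phenyl 4-{6-[4-(benzyloxy)-2,6-dimethoxyphenoxy]-2,3,4-trimethoxyphenoxy}-2,6-dimethoxybenzoate, via acid chloride 18 (not isolated)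
Conditions: (COCl)2, DMF (cat.), CH2Cl2, 0 °C to rt, concentrate; then 17, Et3N, DMAP (cat.), CH2Cl2, rt
Reagents that add atoms: none
Why: Esterification through the acid chloride with DMAP as acyl-transfer catalyst; 2,6-dimethoxybenzoyl chlorides are stable acylating agents for phenols, and because the C1(B) oxygen of 12 is benzylated the activated acid can react only with 17.

Step 11
Reactants: 19 3,4,5-trimethoxy-2-(3,4,5-trimethoxyphenoxy)phenyl 4-{6-[4-(benzyloxy)-2,6-dimethoxyphenoxy]-2,3,4-trimethoxyphenoxy}-2,6-dimethoxybenzoate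
Product: 20 3,4,5-trimethoxy-2-(3,4,5-trimethoxyphenoxy)phenyl 4-[6-(4-hydroxy-2,6-dimethoxyphenoxy)-2,3,4-trimethoxyphenoxy]-2,6-dimethoxybenzoate
Conditions: H2 (1 atm), Pd/C, THF/EtOAc, rt
Reagents that add atoms: none
Why: Hydrogenolysis of a benzyl aryl ether over Pd/C under neutral conditions; aryl esters, diaryl ethers and methyl ethers are not reduced.

Step 12
Reactants: 20 3,4,5-trimethoxy-2-(3,4,5-trimethoxyphenoxy)phenyl 4-[6-(4-hydroxy-2,6-dimethoxyphenoxy)-2,3,4-trimethoxyphenoxy]-2,6-dimethoxybenzoate; 21 2,4,6-trimethoxybenzoic acid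
Product: 23 3,4,5-trimethoxy-2-(3,4,5-trimethoxyphenoxy)phenyl 4-(6-{2,6-dimethoxy-4-[(2,4,6-trimethoxybenzoyl)oxy]phenoxy}-2,3,4-trimethoxyphenoxy)-2,6-dimethoxybenzoate, via 2,4,6-trimethoxybenzoyl chloride 22 (not isolated)
Conditions: 21, (COCl)2, DMF (cat.), CH2Cl2, 0 °C to rt, concentrate; then 20, Et3N, DMAP (cat.), CH2Cl2, rt
Reagents that add atoms: none
Why: Acylation of the unhindered C1(B) phenol (two hydrogen neighbours) by the acid chloride 22 under DMAP catalysis; the hindered D–E ester already present should not transesterify at room temperature.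

Step 13
Reactants: 23 3,4,5-trimethoxy-2-(3,4,5-trimethoxyphenoxy)phenyl 4-(6-{2,6-dimethoxy-4-[(2,4,6-trimethoxybenzoyl)oxy]phenoxy}-2,3,4-trimethoxyphenoxy)-2,6-dimethoxybenzoate
Product: 24 2-{4-[2-(4-{3,4,5-trimethoxy-2-(3,4,5-trimethoxyphenoxy)phenoxy}-3,5-dimethoxyphenoxy)-3,4,5-trimethoxyphenoxy]-3,5-dimethoxyphenoxy}-1,3,5-trimethoxybenzene
Conditions: Ni(cod)2 (30 mol%), 3,4-bis(dicyclohexylphosphino)thiophene (60 mol%), K3PO4, m-xylene, 150 °C, slow Ar sweep
Reagents that add atoms: none
Why: Proposed new method: zerovalent nickel carrying the electron-rich chelating bisphosphine should add oxidatively to the C(acyl)–O bond of each aryl ester, the only activated C–O bonds in 23, giving acyl nickel aryloxides of divalent nickel; aryl migration from the acyl carbon to nickel then de-inserts CO, helped by the two ortho methoxy groups at C2(A)/C6(A) and at C3(D)/C5(D), which twist the carbonyl out of the ring plane, and at 150 °C under an argon sweep the CO leaves the metal. C–O reductive elimination from the resulting aryl nickel aryloxide forms the C1(A)–O–C1(B) and C4(D)–O–C1(E) bonds and returns zerovalent nickel, and the sequence runs once at each ester. The closest known reaction type is the nickel- or palladium-catalysed decarbonylative etherification of aryl esters, which has been shown for aryl esters of azinecarboxylic acids, where a ring nitrogen next to the carboxyl assists; here an ortho methoxy oxygen is counted on as a weak hemilabile donor, and a 2,6-dioxygenated benzoate and a twofold event go beyond that scope. No ring is closed and no stereocentre is formed: two acyclic skeletal C–O bonds are made with loss of two molecules of CO. The selectivity needed is for acyl C–O over methyl C–O and diaryl ether C–O bonds; it is secured by the absence of any organometallic or hydride partner, without which zerovalent nickel does not cleave anisole-type or diaryl ether bonds, and by methyl being the only protecting group. Each aryloxide must also stay on the nickel centre that holds its own aryl partner, and the chelating ligand and low concentration are meant to suppress exchange between metal centres.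

Step 14
Reactants: 24 2-{4-[2-(4-{3,4,5-trimethoxy-2-(3,4,5-trimethoxyphenoxy)phenoxy}-3,5-dimethoxyphenoxy)-3,4,5-trimethoxyphenoxy]-3,5-dimethoxyphenoxy}-1,3,5-trimethoxybenzene
Product: 25 2-{4-[2-(4-{3,4,5-trihydroxy-2-(3,4,5-trihydroxyphenoxy)phenoxy}-3,5-dihydroxyphenoxy)-3,4,5-trihydroxyphenoxy]-3,5-dihydroxyphenoxy}benzene-1,3,5-triol
Conditions: BBr3 (excess), CH2Cl2, −78 °C to rt; then MeOH, degassed H2O, Ar
Reagents that add atoms: none
Why: Lewis acid-mediated ether cleavage; BBr3 complexes each methoxy oxygen and bromide attacks the methyl carbon in an SN2 step that no aryl carbon can undergo, so the five diaryl ether bonds should persist, and hydrolysis of the aryl borates with exclusion of air releases the sixteen hydroxyls.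

## Compound list

1 | 4-hydroxy-2,6-dimethoxybenzaldehyde | COc1cc(O)cc(OC)c1C=O | starting material
2 | 4-(benzyloxy)-2,6-dimethoxybenzaldehyde | COc1cc(OCc2ccccc2)cc(OC)c1C=O | intermediate
3 | 4-(benzyloxy)-2,6-dimethoxyphenyl formate (formed in the flask) | COc1cc(OCc2ccccc2)cc(OC)c1OC=O | intermediate
4 | 4-(benzyloxy)-2,6-dimethoxyphenol (ring B unit) | COc1cc(OCc2ccccc2)cc(OC)c1O | intermediate
5 | 5-bromo-1,2,3-trimethoxybenzene | COc1cc(Br)cc(OC)c1OC | starting material
6 | 6-bromo-2,3,4-trimethoxybenzaldehyde (ring C unit) | COc1cc(Br)c(C=O)c(OC)c1OC | intermediate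
7 | 6-[4-(benzyloxy)-2,6-dimethoxyphenoxy]-2,3,4-trimethoxybenzaldehyde (BC aldehyde) | COc1cc(Oc2c(OC)cc(OCc3ccccc3)cc2OC)c(C=O)c(OC)c1OC | intermediate
8 | 6-[4-(benzyloxy)-2,6-dimethoxyphenoxy]-2,3,4-trimethoxyphenyl formate (formed in the flask) | COc1cc(Oc2c(OC)cc(OCc3ccccc3)cc2OC)c(OC=O)c(OC)c1OC | intermediate
9 | 6-[4-(benzyloxy)-2,6-dimethoxyphenoxy]-2,3,4-trimethoxyphenol (BC phenol) | COc1cc(Oc2c(OC)cc(OCc3ccccc3)cc2OC)c(O)c(OC)c1OC | intermediate
10 | 4-bromo-2,6-dimethoxybenzaldehyde (ring D unit) | COc1cc(Br)cc(OC)c1C=O | starting material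
11 | 4-{6-[4-(benzyloxy)-2,6-dimethoxyphenoxy]-2,3,4-trimethoxyphenoxy}-2,6-dimethoxybenzaldehyde (BCD aldehyde) | COc1cc(Oc2c(OC)cc(OCc3ccccc3)cc2OC)c(Oc2cc(OC)c(C=O)c(OC)c2)c(OC)c1OC | intermediate
12 | 4-{6-[4-(benzyloxy)-2,6-dimethoxyphenoxy]-2,3,4-trimethoxyphenoxy}-2,6-dimethoxybenzoic acid (BCD acid) | COc1cc(Oc2c(OC)cc(OCc3ccccc3)cc2OC)c(Oc2cc(OC)c(C(=O)O)c(OC)c2)c(OC)c1OC | intermediate
13 | 3,4,5-trimethoxyphenol (ring F unit) | COc1cc(O)cc(OC)c1OC | starting material
14 | 2-bromo-3,4,5-trimethoxybenzaldehyde (ring E unit) | COc1cc(C=O)c(Br)c(OC)c1OC | starting material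
15 | 3,4,5-trimethoxy-2-(3,4,5-trimethoxyphenoxy)benzaldehyde (EF aldehyde) | COc1cc(C=O)c(Oc2cc(OC)c(OC)c(OC)c2)c(OC)c1OC | intermediate
16 | 3,4,5-trimethoxy-2-(3,4,5-trimethoxyphenoxy)phenyl formate (formed in the flask) | COc1cc(OC=O)c(Oc2cc(OC)c(OC)c(OC)c2)c(OC)c1OC | intermediate
17 | 3,4,5-trimethoxy-2-(3,4,5-trimethoxyphenoxy)phenol (EF phenol) | COc1cc(O)c(Oc2cc(OC)c(OC)c(OC)c2)c(OC)c1OC | intermediate
18 | 4-{6-[4-(benzyloxy)-2,6-dimethoxyphenoxy]-2,3,4-trimethoxyphenoxy}-2,6-dimethoxybenzoyl chloride (formed in the flask) | COc1cc(Oc2c(OC)cc(OCc3ccccc3)cc2OC)c(Oc2cc(OC)c(C(Cl)=O)c(OC)c2)c(OC)c1OC | intermediate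
19 | 3,4,5-trimethoxy-2-(3,4,5-trimethoxyphenoxy)phenyl 4-{6-[4-(benzyloxy)-2,6-dimethoxyphenoxy]-2,3,4-trimethoxyphenoxy}-2,6-dimethoxybenzoate | COc1cc(Oc2c(OC)cc(OCc3ccccc3)cc2OC)c(Oc2cc(OC)c(C(=O)Oc3cc(OC)c(OC)c(OC)c3Oc3cc(OC)c(OC)c(OC)c3)c(OC)c2)c(OC)c1OC | intermediate
20 | 3,4,5-trimethoxy-2-(3,4,5-trimethoxyphenoxy)phenyl 4-[6-(4-hydroxy-2,6-dimethoxyphenoxy)-2,3,4-trimethoxyphenoxy]-2,6-dimethoxybenzoate | COc1cc(Oc2c(OC)cc(O)cc2OC)c(Oc2cc(OC)c(C(=O)Oc3cc(OC)c(OC)c(OC)c3Oc3cc(OC)c(OC)c(OC)c3)c(OC)c2)c(OC)c1OC | intermediate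
21 | 2,4,6-trimethoxybenzoic acid (ring A unit) | COc1cc(OC)c(C(=O)O)c(OC)c1 | starting material
22 | 2,4,6-trimethoxybenzoyl chloride (formed in the flask) | COc1cc(OC)c(C(Cl)=O)c(OC)c1 | intermediate
23 | 3,4,5-trimethoxy-2-(3,4,5-trimethoxyphenoxy)phenyl 4-(6-{2,6-dimethoxy-4-[(2,4,6-trimethoxybenzoyl)oxy]phenoxy}-2,3,4-trimethoxyphenoxy)-2,6-dimethoxybenzoate (bis-ester, all sixteen hydroxyls methylated) | COc1cc(OC)c(C(=O)Oc2cc(OC)c(Oc3cc(OC)c(OC)c(OC)c3Oc3cc(OC)c(C(=O)Oc4cc(OC)c(OC)c(OC)c4Oc4cc(OC)c(OC)c(OC)c4)c(OC)c3)c(OC)c2)c(OC)c1 | intermediate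
24 | 2-{4-[2-(4-{3,4,5-trimethoxy-2-(3,4,5-trimethoxyphenoxy)phenoxy}-3,5-dimethoxyphenoxy)-3,4,5-trimethoxyphenoxy]-3,5-dimethoxyphenoxy}-1,3,5-trimethoxybenzene (hexadecamethyl ether of 25) | COc1cc(OC)c(Oc2cc(OC)c(Oc3cc(OC)c(OC)c(OC)c3Oc3cc(OC)c(Oc4cc(OC)c(OC)c(OC)c4Oc4cc(OC)c(OC)c(OC)c4)c(OC)c3)c(OC)c2)c(OC)c1 | intermediate
25 | 2-{4-[2-(4-{3,4,5-trihydroxy-2-(3,4,5-trihydroxyphenoxy)phenoxy}-3,5-dihydroxyphenoxy)-3,4,5-trihydroxyphenoxy]-3,5-dihydroxyphenoxy}benzene-1,3,5-triol (CNP0114537.0) | Oc1cc(O)c(Oc2cc(O)c(Oc3cc(O)c(O)c(O)c3Oc3cc(O)c(Oc4cc(O)c(O)c(O)c4Oc4cc(O)c(O)c(O)c4)c(O)c3)c(O)c2)c(O)c1 | target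

## Step count and least certain steps

Total: 14 steps. Longest linear sequence: 11 steps (steps 1, 2, 4, 5, 6, 7, 10, 11, 12, 13, 14).

**Step 13 (key step).** The catalytic cycle may stall after oxidative addition or after CO loss, because C–O reductive elimination from an electron-rich, doubly ortho-substituted aryl nickel aryloxide of divalent nickel is slow. Protonation of the aryl–nickel bond (net decarbonylative ester cleavage), exchange of aryloxide between nickel centres (crossed ethers) and binding of CO to zerovalent nickel may then outrun ether formation. One of the two esters may also fail to react, and the 2,6-dimethoxy groups may shield the acyl C–O bond from oxidative addition.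

Fallback, known chemistry only, setting out from 10 and returning at 24: an iterative Ullmann coupling and Baeyer–Villiger sequence in which every hindered ether carbon enters as the phenol.
- Purchased 2,4,6-trimethoxyphenol F1 is coupled with 10 (CuI, picolinic acid, K3PO4, DMSO) to give 2,6-dimethoxy-4-(2,4,6-trimethoxyphenoxy)benzaldehyde F2.
- mCPBA converts F2 into 2,6-dimethoxy-4-(2,4,6-trimethoxyphenoxy)phenyl formate F3, methanolysed in the flask to 2,6-dimethoxy-4-(2,4,6-trimethoxyphenoxy)phenol F4.
- Coupling of F4 with 6 gives 6-[2,6-dimethoxy-4-(2,4,6-trimethoxyphenoxy)phenoxy]-2,3,4-trimethoxybenzaldehyde F5, oxidised through 6-[2,6-dimethoxy-4-(2,4,6-trimethoxyphenoxy)phenoxy]-2,3,4-trimethoxyphenyl formate F6 to 6-[2,6-dimethoxy-4-(2,4,6-trimethoxyphenoxy)phenoxy]-2,3,4-trimethoxyphenol F7.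
- Coupling of F7 with 10 gives 4-{6-[2,6-dimethoxy-4-(2,4,6-trimethoxyphenoxy)phenoxy]-2,3,4-trimethoxyphenoxy}-2,6-dimethoxybenzaldehyde F8, oxidised through 4-{6-[2,6-dimethoxy-4-(2,4,6-trimethoxyphenoxy)phenoxy]-2,3,4-trimethoxyphenoxy}-2,6-dimethoxyphenyl formate F9 to 4-{6-[2,6-dimethoxy-4-(2,4,6-trimethoxyphenoxy)phenoxy]-2,3,4-trimethoxyphenoxy}-2,6-dimethoxyphenol F10.
- Coupling of F10 with 6 gives 6-(4-{6-[2,6-dimethoxy-4-(2,4,6-trimethoxyphenoxy)phenoxy]-2,3,4-trimethoxyphenoxy}-2,6-dimethoxyphenoxy)-2,3,4-trimethoxybenzaldehyde F11, oxidised through 6-(4-{6-[2,6-dimethoxy-4-(2,4,6-trimethoxyphenoxy)phenoxy]-2,3,4-trimethoxyphenoxy}-2,6-dimethoxyphenoxy)-2,3,4-trimethoxyphenyl formate F12 to 6-(4-{6-[2,6-dimethoxy-4-(2,4,6-trimethoxyphenoxy)phenoxy]-2,3,4-trimethoxyphenoxy}-2,6-dimethoxyphenoxy)-2,3,4-trimethoxyphenol F13.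
- A last copper coupling of F13 with 5 gives 24.

This path is linear and several steps longer than the depside route, but each step is of a type already used in steps 2 to 9.

**Step 4.** C–O bond formation at the doubly ortho-substituted phenoxide of 4 may be slow, so that reductive loss of bromine from 6 and oxidative degradation of the electron-rich phenoxide on copper take over. Fallback, setting out from 4 and returning at 7: nucleophilic aromatic substitution without metal. Purchased 5-fluoro-1,2,3-trimethoxybenzene F14 is formylated under the conditions of step 3 to 6-fluoro-2,3,4-trimethoxybenzaldehyde F15, whose fluoride, activated by the ortho formyl group, is displaced by the phenoxide of 4 (K2CO3, DMSO, 120 °C) to give 7.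

**Step 6.** The phenoxide of 9, flanked by a bulky aryloxy group and a methoxy group, may bind copper poorly, so that the coupling stalls while the aldehyde of 10 degrades in hot basic DMSO. Fallback, setting out from 9 and returning at 11: nucleophilic aromatic substitution on purchased 4-fluoro-2,6-dimethoxybenzaldehyde F16 (K2CO3, DMF, 100 °C), whose fluoride is para to the formyl group and has no ortho substituent.

**Step 14.** Demethylation at sixteen sites may stop short as partly borylated intermediates precipitate, and the pyrogallol-type rings may be oxidised by air during aqueous work-up and chromatography of the very polar product. Fallback, setting out from 24 and returning at 25: derivatise, purify, release. The crude product of the BBr3 reaction is acetylated at once (Ac2O, pyridine) to the hexadecaacetate F17, which is stable to air and can be separated on silica from incompletely demethylated material. Acid methanolysis of F17 (HCl, degassed MeOH, Ar) then releases 25 without exposing phenoxides to air.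

## Further compounds

F1 | step 13 | 2,4,6-trimethoxyphenol | COc1cc(OC)c(O)c(OC)c1
F2 | step 13 | 2,6-dimethoxy-4-(2,4,6-trimethoxyphenoxy)benzaldehyde | COc1cc(OC)c(Oc2cc(OC)c(C=O)c(OC)c2)c(OC)c1
F3 | step 13 | 2,6-dimethoxy-4-(2,4,6-trimethoxyphenoxy)phenyl formate | COc1cc(OC)c(Oc2cc(OC)c(OC=O)c(OC)c2)c(OC)c1
F4 | step 13 | 2,6-dimethoxy-4-(2,4,6-trimethoxyphenoxy)phenol | COc1cc(OC)c(Oc2cc(OC)c(O)c(OC)c2)c(OC)c1
F5 | step 13 | 6-[2,6-dimethoxy-4-(2,4,6-trimethoxyphenoxy)phenoxy]-2,3,4-trimethoxybenzaldehyde | COc1cc(Oc2c(OC)cc(Oc3c(OC)cc(OC)cc3OC)cc2OC)c(C=O)c(OC)c1OC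
F6 | step 13 | 6-[2,6-dimethoxy-4-(2,4,6-trimethoxyphenoxy)phenoxy]-2,3,4-trimethoxyphenyl formate | COc1cc(Oc2c(OC)cc(Oc3c(OC)cc(OC)cc3OC)cc2OC)c(OC=O)c(OC)c1OC
F7 | step 13 | 6-[2,6-dimethoxy-4-(2,4,6-trimethoxyphenoxy)phenoxy]-2,3,4-trimethoxyphenol | COc1cc(Oc2c(OC)cc(Oc3c(OC)cc(OC)cc3OC)cc2OC)c(O)c(OC)c1OC
F8 | step 13 | 4-{6-[2,6-dimethoxy-4-(2,4,6-trimethoxyphenoxy)phenoxy]-2,3,4-trimethoxyphenoxy}-2,6-dimethoxybenzaldehyde | COc1cc(Oc2c(OC)cc(Oc3c(OC)cc(OC)cc3OC)cc2OC)c(Oc2cc(OC)c(C=O)c(OC)c2)c(OC)c1OC
F9 | step 13 | 4-{6-[2,6-dimethoxy-4-(2,4,6-trimethoxyphenoxy)phenoxy]-2,3,4-trimethoxyphenoxy}-2,6-dimethoxyphenyl formate | COc1cc(Oc2c(OC)cc(Oc3c(OC)cc(OC)cc3OC)cc2OC)c(Oc2cc(OC)c(OC=O)c(OC)c2)c(OC)c1OC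
F10 | step 13 | 4-{6-[2,6-dimethoxy-4-(2,4,6-trimethoxyphenoxy)phenoxy]-2,3,4-trimethoxyphenoxy}-2,6-dimethoxyphenol | COc1cc(Oc2c(OC)cc(Oc3c(OC)cc(OC)cc3OC)cc2OC)c(Oc2cc(OC)c(O)c(OC)c2)c(OC)c1OC
F11 | step 13 | 6-(4-{6-[2,6-dimethoxy-4-(2,4,6-trimethoxyphenoxy)phenoxy]-2,3,4-trimethoxyphenoxy}-2,6-dimethoxyphenoxy)-2,3,4-trimethoxybenzaldehyde | COc1cc(Oc2c(OC)cc(Oc3c(OC)cc(OC)cc3OC)cc2OC)c(Oc2cc(OC)c(Oc3cc(OC)c(OC)c(OC)c3C=O)c(OC)c2)c(OC)c1OC
F12 | step 13 | 6-(4-{6-[2,6-dimethoxy-4-(2,4,6-trimethoxyphenoxy)phenoxy]-2,3,4-trimethoxyphenoxy}-2,6-dimethoxyphenoxy)-2,3,4-trimethoxyphenyl formate | COc1cc(Oc2c(OC)cc(Oc3c(OC)cc(OC)cc3OC)cc2OC)c(Oc2cc(OC)c(Oc3cc(OC)c(OC)c(OC)c3OC=O)c(OC)c2)c(OC)c1OC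
F13 | step 13 | 6-(4-{6-[2,6-dimethoxy-4-(2,4,6-trimethoxyphenoxy)phenoxy]-2,3,4-trimethoxyphenoxy}-2,6-dimethoxyphenoxy)-2,3,4-trimethoxyphenol | COc1cc(Oc2c(OC)cc(Oc3c(OC)cc(OC)cc3OC)cc2OC)c(Oc2cc(OC)c(Oc3cc(OC)c(OC)c(OC)c3O)c(OC)c2)c(OC)c1OC
F14 | step 4 | 5-fluoro-1,2,3-trimethoxybenzene | COc1cc(F)cc(OC)c1OC
F15 | step 4 | 6-fluoro-2,3,4-trimethoxybenzaldehyde | COc1cc(F)c(C=O)c(OC)c1OC
F16 | step 6 | 4-fluoro-2,6-dimethoxybenzaldehyde | COc1cc(F)cc(OC)c1C=O
F17 | step 14 | hexadecaacetate of 25 (every hydroxyl of 25 acetylated) | CC(=O)Oc1cc(OC(C)=O)c(Oc2cc(OC(C)=O)c(Oc3cc(OC(C)=O)c(OC(C)=O)c(OC(C)=O)c3Oc3cc(OC(C)=O)c(Oc4cc(OC(C)=O)c(OC(C)=O)c(OC(C)=O)c4Oc4cc(OC(C)=O)c(OC(C)=O)c(OC(C)=O)c4)c(OC(C)=O)c3)c(OC(C)=O)c2)c(OC(C)=O)c1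
A1 | alternative 1 | methyl 4-[4-(benzyloxy)-3,5-dimethoxyphenoxy]-3,5-dioxohexanoate (racemic) | COC(=O)CC(=O)C(Oc1cc(OC)c(OCc2ccccc2)c(OC)c1)C(C)=O
A2 | alternative 1 | 2-[4-(benzyloxy)-3,5-dimethoxyphenoxy]benzene-1,3,5-triol | Oc1cc(O)c(Oc2cc(OC)c(OCc3ccccc3)c(OC)c2)c(O)c1
A3 | alternative 1 | 5-[4-(benzyloxy)-3,5-dimethoxyphenoxy]-4-hydroxy-6-methyl-2H-pyran-2-one | CC1=C(Oc2cc(OC)c(OCc3ccccc3)c(OC)c2)C(O)=CC(=O)O1
A4 | alternative 2 | 4-[(Z)-2-{2,6-dimethoxy-4-(2,4,6-trimethoxyphenoxy)phenoxy}ethenyl]-2,3,4-trimethoxycyclobut-2-en-1-one (racemic) | COC1=C(OC)C(OC)(/C=C\Oc2c(OC)cc(Oc3c(OC)cc(OC)cc3OC)cc2OC)C1=O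
A5 | alternative 2 | (3Z,5Z)-6-[2,6-dimethoxy-4-(2,4,6-trimethoxyphenoxy)phenoxy]-2,3,4-trimethoxyhexa-1,3,5-trien-1-one | COC(=C=O)/C(OC)=C(OC)\C=C/Oc1c(OC)cc(Oc2c(OC)cc(OC)cc2OC)cc1OC
A6 | alternative 2 | 6-[2,6-dimethoxy-4-(2,4,6-trimethoxyphenoxy)phenoxy]-2,3,4-trimethoxyphenol | COc1cc(Oc2c(OC)cc(Oc3c(OC)cc(OC)cc3OC)cc2OC)c(O)c(OC)c1OC
A7 | alternative 3 | 2,3,4-trimethoxy-6-(trimethylsilyl)phenyl trifluoromethanesulfonate | COc1cc([Si](C)(C)C)c(OS(=O)(=O)C(F)(F)F)c(OC)c1OC
A8 | alternative 3 | 3,4,5-trimethoxybenzyne (1,2-didehydro-3,4,5-trimethoxybenzene) | COC1=C(OC)C(OC)=CC#C1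
A9 | alternative 3 | 4-chloro-2,6-dimethoxyphenol | COc1cc(Cl)cc(OC)c1O
A10 | alternative 3 | 1-(4-chloro-2,6-dimethoxyphenoxy)-2-iodo-3,4,5-trimethoxybenzene | COc1cc(Oc2c(OC)cc(Cl)cc2OC)c(I)c(OC)c1OC
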